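**Conventions and assumptions**

- Terpenoid numbering is used throughout: ring A = C1–C5, C10; ring B = C5–C10; C11 = CH2 on C9; C17 = exocyclic methylene carbon on C8; C18 = methyl on C4; C20 = methyl on C10. The face of the decalin that carries H-5, C20 and H-9 is called α, the other face β.
- Remark on the chemistry: in step 4 the lipase is assumed to follow the usual size-based model (bridgehead CH = large, CH2 = medium), so that the (7R)-alcohol is acylated and the required (7S)-alcohol is recovered.

## Analysis of the target

The target 50 is a cis-fused decalin with an exocyclic methylene at C8 and a CH2 group (C11) on C9 that is bonded to C3 of a fully substituted 2-methoxy-4-pyranone carrying a methyl ester and a methyl group. Five contiguous stereocentres (C3, C4, C5, C10, C9) must be set. H-5, C20, C18 and H-9 are α; the C3 hydroxyl, the 3-formyloxy-3-methylbutyl chain on C4 and C11 are β. The ring fusion is therefore cis, C11 is trans to C20, and the secondary hydroxyl is cis to the side chain. C4 and C10 are both quaternary and 1,3-related across C5, so ring A is crowded and its centres cannot be corrected by epimerisation.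

The sensitive groups are:
- the tertiary formate, which must be made beside a free secondary alcohol and is labile to bases, hydrides and nucleophiles;
- the C8 methylene next to the C9 stereocentre, which rules out hydrogenation and unselective alkene hydration;
- the methoxypyranone ester, which is sensitive to nucleophiles and has an isomeric 4-methoxy-2-pyranone.

The strategy rests on one structural feature. C1, C2, C5, C6, C7, C10 and C20 are the carbon skeleton of creosol 4, and C3–C4 is a two-carbon enol ether. Ring A, with its oxygen already on C3, can therefore be closed as the cyclohexene ring of a bicyclo[2.2.2]octenone by oxidative dearomatisation and cycloaddition. The keto bridge of that bicycle becomes C7–C6 of ring B when an alkenyl group supplying C8, C9 and C11 is added and an oxy-Cope shift follows. One consequence must be dealt with inside the plan: the bridge oxygen ends on C7, not C8. The C8 methylene therefore cannot come from direct olefination of that carbonyl. It has to be built through the C7 enolate, and the C7 oxygen has to be removed afterwards.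

## Retrosynthetic reasoning

**50 ⇒ 49 ⇒ 48.** The last two operations are removal of a silyl group from the C3 oxygen and formylation of the tertiary alcohol. The two hydroxyls cannot be told apart by an acylating agent, so the secondary one stays masked from the moment it is created, and the labile formate is made only when no basic or reducing step remains.

**48 ⇒ 39 + 45.** The C11–C3' bond is cut. The complete methoxypyranone 45 is attached in one step by an sp3–sp2 cross-coupling of the organozinc derived from iodide 39. This keeps C11 at the alcohol/iodide oxidation level and so avoids a β,γ-unsaturated aldehyde at C9 that could epimerise or slip into conjugation. It also settles the 2-methoxy-4-pyranone regiochemistry on a small fragment. Fragment 45 comes from 43 and 42, and 42 from 40 and 41 by acylative ring closure.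

**39 ⇒ 38 ⇒ 37 ⇒ 36 ⇒ 35.** The tertiary alcohol is traced back to a prenyl group through its epoxide. A hydrogen-atom-transfer or mercury-based hydration would also attack the C8 methylene. A peracid discriminates in favour of the trisubstituted alkene, and hydride then opens the epoxide at its secondary carbon. This must precede the pyranone, which would not survive the hydride.

**35 ⇒ 34 ⇒ 33 ⇒ 32.** The C3 carbinol comes from the C3 ketone. A bulky hydride on the saturated ketone 33 should attack from the convex α face and give the axial β-alcohol. The C1=C2 alkene of 32 is removed first by conjugate reduction, which leaves the two isolated alkenes alone.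

**32 ⇒ 30 ⇒ 27 (+ 28).** The quaternary C4 is made by two alkylations of enone 27. Because C10 is quaternary, C4 is the only enolisable position. The group introduced second enters anti to the C5–C6 bond, so the prenyl group goes in first and the methyl group second.

**27 ⇒ 26 ⇒ 25.** The enone is the oxidation product of the allylic C3 alcohol, whose oxygen is the one brought in by the enol ether.

**25 ⇒ 24 ⇒ 23 ⇒ 22 ⇒ 19.** This is the repair of ring B. The oxy-Cope step delivers a C7 enolate of defined regiochemistry (C7=C8), kept as silyl enol ether 19. C17 is attached to C8 by a Mannich methylenation to give 22. The C7 oxygen is then removed by 1,2-reduction, carbonate formation and palladium-catalysed formate hydrogenolysis. That last reaction places hydrogen on the more substituted allyl terminus (C7) and leaves the alkene exocyclic.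

**19 ⇒ 16.** The C9–C10 bond is cut (anionic oxy-Cope; the C2–C7 bond is re-formed in the backward sense). The forward reaction closes ring B cis-fused and sets C10 and C9 together from the alkene geometry.

**16 ⇒ 10 + 14.** The C7–C8 bond is cut: addition of the (E)-alkenyl metal from 14 to ketone 10. 14 comes from 12 and from propargyl alcohol 11.

**10 ⇒ 9 ⇒ 8 ⇒ 7 ⇒ 6.** The two ketal methoxy groups are removed reductively before the alkenyl addition, so that C6 is already CH2 and the oxy-Cope enolate is the only regiochemical handle in ring B. The racemic cycloadduct is resolved as its free alcohol at the earliest point, and the alcohol is then silylated. A 4-methoxybenzyl ether is used in place of a plain benzyl ether in the dienophile because it can be removed oxidatively without touching the strained alkene.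

**6 ⇒ 4 + 3 (via 5).** The C2–C3 and C4–C5 bonds are cut: oxidative dearomatisation of 4 to the dienone 5 and its Diels–Alder reaction with enol ether 3. This one step makes ring A, three stereocentres and the oxygen at C3 from two simple compounds. 3 is made from 1 and 2.

## Alternatives that were turned down

**Alternative 1:** The C9–C10 bond is disconnected in a ring-A cyclohexene taken from the chiral pool. Forward, the alkenyl iodide of A2 would add across the C1=C10 alkene in an intramolecular Heck reaction (6-exo), with β-hydride elimination towards C2, to give the cis-decalin A1 with a C8 ketone and a C9 exocyclic methylene.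
- For it: the absolute configuration comes from the starting material, so no resolution is needed. The oxygen sits on C8, so the methylene is one olefination away. The enone of A1 could accept the pyranone at C11 by conjugate addition. On these three points it is stronger than the chosen route.
- Against it: A2 already contains C3, C4 (quaternary) and C5, and has to be built linearly with full stereocontrol before the key step is even tried. The Heck reaction must form a quaternary centre on a trisubstituted alkene flanked by the quaternary C4. C9 is not set by the key step at all; it would arise later by protonation of an enolate next to C10.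
- Comparison: the chosen strategy makes ring A and three centres in one step from commodity chemicals, and its oxy-Cope step fixes C9 and C10 together. It pays with a resolution and a carbonyl transposition in ring B.

**Alternative 2:** Here too the decalin comes from an anionic oxy-Cope rearrangement. The bicycle A4 would be assembled from a Birch-reduced methoxyarene and a ketene equivalent. Its potassium alkoxide would rearrange, with the enolate trapped as the C8 enol triflate A3.
- For it: the enolate oxygen lands on C8, the correct ring-B carbon, and the C4 side chain and C11 are carried from the start. On the first point it is stronger than the chosen route.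
- Against it: the Diels–Alder reaction that makes A4 must join a tetrasubstituted methoxydiene to a β-substituted ketene equivalent, creating two fully substituted bridgeheads. This is far more demanding in rate and regiochemistry than the reaction of a reactive dienone with a simple enol ether. Birch reduction and diene isomerisation give isomer mixtures. The material is racemic and has no convenient handle for resolution. Converting the C8 triflate of A3 into an exocyclic methylene is also not direct, since one-carbon coupling gives the endocyclic alkene.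
- Comparison: the chosen strategy keeps the same ring-B logic but starts from a cycloaddition of a well-established type and a resolvable alcohol. It accepts the C7 to C8 shift as the price.

**Alternative 3:** The C5–C10 and C8–C9 bonds are both disconnected. Trienoate A6 would undergo an intramolecular Diels–Alder reaction to give the cis-fused octalin ester A5.
- For it: both rings and the centres C5, C10 and C9 come from one step, and the precursor is acyclic and can be made enantiomerically pure by standard asymmetric C–C bond formation. In the number of bonds formed in the key step it is stronger than the chosen route.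
- Against it: the (Z)-diene reaches the s-cis conformation with difficulty and tends to undergo 1,5-hydrogen shift. The β,β-disubstituted (Z)-enoate is a weak dienophile. Endo/exo and facial control by the C3 and C4 substituents is not secured. A5 still lacks the quaternary C4, since its C4 carries a hydrogen, and has no functional group at C8. Installing the C4 methyl would need a C3 ketone with two enolisable sides.
- Comparison: in the chosen strategy the C3 enone has a single enolisable position, and the ring-B carbonyl is already placed next to C8.

Key step: step 2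

## Route

Step 1
Reactants: 1 4-methoxybenzyl alcohol; 2 vinyl acetate
Product: 3 4-methoxybenzyl vinyl ether
Conditions: [Ir(cod)Cl]2 (1 mol%), Na2CO3, toluene, 100 °C
Reagents that add atoms: none
Why: Iridium-catalysed transfer vinylation of a primary benzylic alcohol; the carbonate keeps the medium basic so that the acid-sensitive enol ether is not converted into an acetal.

Step 2
Reactants: 4 creosol; 3 4-methoxybenzyl vinyl ether
Product: 6 racemic bicyclo[2.2.2]octenone dimethyl ketal with the 4-methoxybenzyloxy group on C3, via masked o-benzoquinone 5 (not isolated)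
Conditions: PhI(OAc)2 (1.2 equiv), 3 (10 equiv), MeOH, slow addition of 4, 0 °C → rt
Reagents that add atoms: methanol, CO
Why: PhI(OAc)2 oxidises the phenol through an aryloxy-iodane and methanol adds at the methoxy-bearing carbon, giving the 6,6-dimethoxy-2,4-dienone 5, which is not isolated. 5 is an electron-poor diene locked s-cis (C2=C1–C10=C5) and combines with the electron-rich alkene of 3 in a concerted inverse-electron-demand Diels–Alder reaction; the closest known reaction type is the cycloaddition of masked o-benzoquinones with benzyl vinyl ether. Ring A (C1, C2, C3, C4, C5, C10) closes by intermolecular [4+2] addition as the cyclohexene ring of a bicyclo[2.2.2]octenone, the C2–C3 and C4–C5 bonds forming suprafacially on both partners. The regiochemistry follows from polarisation: the nucleophilic CH2 terminus of 3 (C4) bonds to the δ-carbon of the dienone (C5), so the oxygen-bearing carbon C3 ends next to the bridgehead C2 that is α to the ketone. The bridgeheads C2 and C5 are fixed relative to each other by the bicyclic frame, and C3 is set by the endo transition state, which places the alkoxy group under the diene and hence syn to the new C1=C10 bond. The two faces of 5 are equivalent, so 6 is racemic and is resolved in step 4. The step needs 5 to be trapped faster than it dimerises; the methyl group on C10 makes the dienophilic C5=C10 bond of 5 trisubstituted and slows dimerisation, and 3 is used in excess with slow addition of 4.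

Step 3
Reactants: 6 racemic 4-methoxybenzyl ether
Product: 7 racemic 7-hydroxy-3,3-dimethoxy-5-methylbicyclo[2.2.2]oct-5-en-2-one
Conditions: DDQ, CH2Cl2/pH 7 buffer, 0 °C → rt
Reagents that add atoms: none
Why: Oxidative cleavage of a 4-methoxybenzyl ether (hydride abstraction, then hydrolysis of the oxocarbenium ion); ketone, ketal and the strained trisubstituted alkene are inert, which hydrogenolysis of a plain benzyl ether would not guarantee.

Step 4
Reactants: 7 racemic alcohol; 2 vinyl acetate (acyl donor)
Product: 8 (1S,4S,7S)-7-hydroxy-3,3-dimethoxy-5-methylbicyclo[2.2.2]oct-5-en-2-one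
Conditions: lipase from Burkholderia cepacia (immobilised), t-BuOMe, 30 °C, run past half conversion; chromatography
Reagents that add atoms: none
Why: Lipase-catalysed kinetic resolution by irreversible acylation; the carbinol carbon is flanked by a bridgehead CH (large) and a CH2 (medium), so the (7R)-alcohol should be acylated and (1S,4S,7S)-8 recovered as the unreacted alcohol in high enantiomeric purity.

Step 5
Reactants: 8 (1S,4S,7S)-alcohol
Product: 9 (1S,4S,7S)-7-(tert-butyldimethylsilyloxy)-3,3-dimethoxy-5-methylbicyclo[2.2.2]oct-5-en-2-one
Conditions: t-BuMe2SiCl, imidazole, DMF, rt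
Reagents that add atoms: tert-butyldimethylsilyl chloride, CC(C)(C)[Si](C)(C)Cl
Why: Standard silylation; it masks the β-hydroxy ketone so that no alkoxide capable of retro-aldol opening of the bicycle can form in steps 9 and 10.

Step 6
Reactants: 9 silyl ether ketal
Product: 10 (1S,4R,7S)-7-(tert-butyldimethylsilyloxy)-5-methylbicyclo[2.2.2]oct-5-en-2-one
Conditions: SmI2 (5 equiv), THF/MeOH, rt
Reagents that add atoms: none
Why: SmI2 reduction of an α-alkoxy ketone (electron transfer to the carbonyl, loss of methoxide, protonation of the samarium enolate, twice), a reaction established for 3,3-dimethoxybicyclo[2.2.2]octenones; C6 becomes CH2 before ring B is formed.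

Step 7
Reactants: 11 propargyl alcohol
Product: 12 4-methoxybenzyl propargyl ether
Conditions: NaH, 4-MeOC6H4CH2Cl, Bu4NI (cat.), THF, 0 °C → rt
Reagents that add atoms: 4-methoxybenzyl chloride, COc1ccc(CCl)cc1
Why: Williamson ether synthesis on a primary alkoxide with a reactive benzylic chloride.

Step 8
Reactants: 12 4-methoxybenzyl propargyl ether
Product: 14 (E)-1-iodo-3-(4-methoxybenzyloxy)prop-1-ene, via alkenylzirconocene chloride 13 (not isolated)
Conditions: Cp2Zr(H)Cl, THF, rt; then I2, 0 °C
Reagents that add atoms: iodine, II
Why: Hydrozirconation adds Zr–H syn and anti-Markovnikov, placing zirconium on the terminal carbon with (E) geometry; iodinolysis of the C–Zr bond proceeds with retention.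

Step 9
Reactants: 14 (E)-alkenyl iodide; 10 bicyclic ketone
Product: 16 tertiary alkenyl carbinol with the alkenyl group syn to the C1=C10 bridge, via alkenyllithium 15 (not isolated)
Conditions: t-BuLi (2.1 equiv), Et2O, −78 °C; then 10, THF, −78 → −40 °C; H2O
Reagents that add atoms: none
Why: Iodine–lithium exchange with retention of alkene geometry, then 1,2-addition; the nucleophile should enter from the face flanked by the C1=C10 bridge because the C3–C4 bridge shields the other face with its inward hydrogens, which places the alkenyl group where the oxy-Cope shift needs it.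

Step 10
Reactants: 16 tertiary alkenyl carbinol
Product: 19 cis-fused C7 trimethylsilyl enol ether, via potassium alkoxide 17 (not isolated), via potassium enolate 18 (not isolated)
Conditions: KH, 18-crown-6, THF, 0 °C → rt; then Me3SiCl/Et3N, −78 °C
Reagents that add atoms: chlorotrimethylsilane, C[Si](C)(C)Cl
Why: Anionic oxy-Cope rearrangement of the 1,5-diene C9=C8–C7–C2–C1=C10 through the boat transition state enforced by the bicycle: C9–C10 forms on the face of C10 that carries the C6 bridge, so ring B is cis-fused (H-5 and C20 cis), and the (E) geometry places C11 trans to C20 at C9. The enolate is formed only as the C7=C8 isomer and silylation preserves that regiochemistry.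

Step 11
Reactants: 19 silyl enol ether
Product: 22 α-methylene ketone (C7 ketone, C8=C17), via Mannich base 20 (not isolated), via trimethylammonium iodide 21 (not isolated)
Conditions: CH2=NMe2+ I−, CH2Cl2, rt; MeI, Et2O; then aq. NaHCO3/CH2Cl2, rt
Reagents that add atoms: dimethyl(methylidene)ammonium iodide, C=[N+](C)C.[I-]
Why: Mannich reaction of the silyl enol ether at C8, N-methylation and E1cB loss of trimethylamine (α-methylenation); it attaches C17 to C8 through the only regio-defined enol derivative, and the bicarbonate conditions limit isomerisation of the exocyclic enone to the C8=C9 isomer.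

Step 12
Reactants: 22 α-methylene ketone
Product: 23 C7 allylic alcohol (epimers at C7)
Conditions: NaBH4, CeCl3·7H2O, MeOH, −78 °C
Reagents that add atoms: none
Why: Luche reduction gives clean 1,2-reduction of the enone; the C7 configuration is of no consequence because C7 becomes CH2.

Step 13
Reactants: 23 allylic alcohol
Product: 24 C7 allylic methyl carbonate
Conditions: ClCO2Me, pyridine, DMAP (cat.), CH2Cl2, 0 °C
Reagents that add atoms: methyl chloroformate, COC(=O)Cl
Why: Acylation of a secondary allylic alcohol to give an ionisable leaving group for palladium.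

Step 14
Reactants: 24 allylic carbonate
Product: 25 cis-octalin with C8 exocyclic methylene, C1=C2, 3α-silyloxy and 9β-CH2O-(4-methoxybenzyl)
Conditions: Pd2(dba)3 (2.5 mol%), n-Bu3P (10 mol%), HCO2H, Et3N, THF, 65 °C
Reagents that add atoms: none
Why: Palladium-catalysed formate hydrogenolysis of an allylic carbonate: ionisation gives the π-allyl complex over C7–C8–C17, formate decarboxylates to a palladium hydride, and hydride is delivered to the more substituted terminus C7, leaving the less substituted, exocyclic alkene. The silyl ether at the other allylic position is not a leaving group.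

Step 15
Reactants: 25 silyl ether
Product: 26 3α-allylic alcohol
Conditions: Bu4NF, THF, 0 °C → rt
Reagents that add atoms: none
Why: Fluoride cleavage of the secondary silyl ether; the benzylic ether at C11 is untouched.

Step 16
Reactants: 26 allylic alcohol
Product: 27 Δ1-3-ketone (enone)
Conditions: Dess–Martin periodinane, NaHCO3, CH2Cl2, 0 °C → rt
Reagents that add atoms: none
Why: Mild oxidation of an allylic secondary alcohol; the isolated alkene and the electron-rich benzyl ether are stable under buffered conditions.

Step 17
Reactants: 27 enone; 28 prenyl bromide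
Product: 30 4-prenyl enone (epimers at C4), via lithium dienolate 29 (not isolated)
Conditions: LiN(i-Pr)2 (1.05 equiv), THF, −78 °C; then 28, −78 → −30 °C
Reagents that add atoms: none
Why: Kinetic α'-deprotonation; C4 is the only enolisable carbon because the γ-carbon C10 is quaternary, and the cross-conjugated enolate is C-alkylated by the reactive allylic bromide.

Step 18
Reactants: 30 4-prenyl enone
Product: 32 4α-methyl-4β-prenyl enone, via lithium enolate 31 (not isolated)
Conditions: LiN(i-Pr)2 (1.3 equiv), THF, −78 → −40 °C; MeI, DMPU, −78 → 0 °C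
Reagents that add atoms: iodomethane, CI
Why: Alkylation of the tetrasubstituted enolate: allylic strain keeps H-5 in the enolate plane and the C5–C6 bond perpendicular to it, so methyl iodide should attack anti to C6 on the convex α face of the cis-decalin. This gives C18 α and the prenyl group β.

Step 19
Reactants: 32 quaternary enone
Product: 33 saturated C3 ketone
Conditions: [(Ph3P)CuH]6 (0.4 equiv), H2O (2 equiv), toluene/THF, rt
Reagents that add atoms: none
Why: Copper hydride conjugate reduction of the enone; the copper enolate is protonated by water, and the prenyl and exocyclic alkenes are not reduced.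

Step 20
Reactants: 33 C3 ketone
Product: 34 3β-alcohol
Conditions: LiBH(s-Bu)3, THF, −78 °C; then NaOH, H2O2
Reagents that add atoms: none
Why: The bulky trialkylborohydride attacks equatorially from the convex α face (the β face is blocked by the syn-axial C6), giving the axial 3β-alcohol cis to the prenyl group, as in reductions of 4,4-disubstituted terpenoid 3-ketones.

Step 21
Reactants: 34 3β-alcohol
Product: 35 3β-triethylsilyl ether
Conditions: Et3SiOTf, 2,6-lutidine, CH2Cl2, −78 → 0 °C
Reagents that add atoms: triethylsilyl triflate, CC[Si](CC)(CC)OS(=O)(=O)C(F)(F)F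
Why: A silyl triflate silylates even the hindered axial alcohol; the group prevents tetrahydrofuran formation in step 22, differentiates the two hydroxyls, and can be removed at the end without base.

Step 22
Reactants: 35 silyl ether with prenyl group
Product: 36 side-chain epoxide (epimers at the epoxide CH)
Conditions: mCPBA (1.05 equiv), NaHCO3, CH2Cl2, −20 → 0 °C
Reagents that add atoms: 3-chloroperbenzoic acid, OOC(=O)c1cccc(Cl)c1
Why: Peracid epoxidation favours the more nucleophilic trisubstituted alkene over a 1,1-disubstituted exocyclic methylene (the selectivity known from limonene); the C8 methylene is further shielded by the substituents on C9 and C10.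

Step 23
Reactants: 36 epoxide
Product: 37 tertiary alcohol (3-hydroxy-3-methylbutyl chain on C4)
Conditions: LiAlH4, THF, 0 °C → rt
Reagents that add atoms: none
Why: SN2 opening of a trisubstituted epoxide by hydride at the less substituted carbon gives the tertiary alcohol; silyl and benzyl ethers and isolated alkenes are inert.

Step 24
Reactants: 37 4-methoxybenzyl ether
Product: 38 C11 primary alcohol
Conditions: DDQ, CH2Cl2/pH 7 buffer, 0 °C
Reagents that add atoms: none
Why: Oxidative removal of the 4-methoxybenzyl group; the triethylsilyl ether, tertiary alcohol and exocyclic alkene tolerate the buffered conditions.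

Step 25
Reactants: 38 primary alcohol
Product: 39 C11 iodide
Conditions: I2, PPh3, imidazole, CH2Cl2, 0 °C → rt
Reagents that add atoms: iodine, II
Why: Appel-type iodination through the alkoxyphosphonium ion; only the primary alcohol reacts at this temperature.

Step 26
Reactants: 40 methyl acetoacetate; 41 malonyl dichloride
Product: 42 methyl 4-hydroxy-2-methyl-6-oxo-6H-pyran-3-carboxylate
Conditions: CH2Cl2, 0 °C → reflux (HCl evolution)
Reagents that add atoms: none
Why: C-acylation of the β-keto ester by one acid chloride and O-acylation of the acetyl enol by the other closes the 4-hydroxy-2-pyranone ring, a known pyranone synthesis.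

Step 27
Reactants: 42 hydroxypyranone
Product: 43 methyl 4-hydroxy-5-iodo-2-methyl-6-oxo-6H-pyran-3-carboxylate
Conditions: N-iodosuccinimide, MeCN, rt
Reagents that add atoms: N-iodosuccinimide, O=C1CCC(=O)N1I
Why: Electrophilic iodination at the only free, enol-activated ring carbon.

Step 28
Reactants: 43 iodo hydroxypyranone
Product: 45 methyl 5-iodo-6-methoxy-2-methyl-4-oxo-4H-pyran-3-carboxylate, via methoxypyrylium triflate 44 (not isolated)
Conditions: MeOTf, CH2Cl2, rt; then aq. NaHCO3
Reagents that add atoms: methyl triflate, COS(=O)(=O)C(F)(F)F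
Why: The neutral hydroxypyranone is methylated by the hard electrophile on the lactone carbonyl oxygen, its most basic site (the 4-hydroxyl is hydrogen-bonded to the ester and flanked by iodine); deprotonation gives the 2-methoxy-4-pyranone. Any 4-methoxy-2-pyranone isomer is removed here, on the small fragment.

Step 29
Reactants: 39 C11 iodide; 45 iodo methoxypyranone
Product: 48 coupled methoxypyranone with 3β-triethylsilyloxy and free tertiary alcohol, via dilithio species 46 (not isolated), via alkylzinc chloride 47 (not isolated)
Conditions: t-BuLi (3.2 equiv), Et2O/pentane, −78 °C; ZnCl2, THF, −78 °C → rt; then 45, Pd(OAc)2 (5 mol%), SPhos (10 mol%), THF, 40 °C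
Reagents that add atoms: none
Why: Negishi coupling: the first equivalent of t-BuLi deprotonates the tertiary alcohol, iodine–lithium exchange and transmetalation give the primary alkylzinc, and palladium with a bulky biaryl phosphine joins it to the α-iodo enone carbon of 45. No base is needed, and the ester and methoxypyranone are tolerated by the organozinc.

Step 30
Reactants: 48 tertiary alcohol
Product: 49 tertiary formate with 3β-triethylsilyloxy
Conditions: HCO2H/Ac2O (premixed, 50 °C, then cooled), pyridine, DMAP (cat.), CH2Cl2, 0 °C → rt
Reagents that add atoms: acetic formic anhydride, CC(=O)OC=O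
Why: The mixed anhydride transfers its formyl group (the more electrophilic, less hindered carbonyl) to the only free hydroxyl; the C3 oxygen is still silylated.

Step 31
Reactants: 49 silylated formate
Product: 50 target CNP0292250.1
Conditions: HF·pyridine, pyridine, THF, 0 °C → rt
Reagents that add atoms: none
Why: Fluoride desilylation under weakly acidic, non-nucleophilic conditions that should spare the formate, the methoxypyranone ester and the exocyclic alkene.

## Compound list

1 | 4-methoxybenzyl alcohol | COc1ccc(CO)cc1 | starting material
2 | vinyl acetate | C=COC(C)=O | starting material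
3 | 4-methoxybenzyl vinyl ether | C=COCc1ccc(OC)cc1 | intermediate
4 | creosol (2-methoxy-4-methylphenol) | Cc1ccc(O)c(OC)c1 | starting material
5 | 6,6-dimethoxy-4-methylcyclohexa-2,4-dien-1-one (masked o-benzoquinone) | O=C1C=CC(C)=CC1(OC)OC | intermediate (not isolated)
6 | rac-(1S,4S,7S)-3,3-dimethoxy-7-[(4-methoxybenzyl)oxy]-5-methylbicyclo[2.2.2]oct-5-en-2-one, ether group syn to the C5=C6 bridge (racemic; SMILES shows the enantiomer carried on) | O=C1C(OC)(OC)[C@H]2C[C@H](OCc3ccc(OC)cc3)[C@@H]1C=C2C | intermediate
7 | rac-(1S,4S,7S)-7-hydroxy-3,3-dimethoxy-5-methylbicyclo[2.2.2]oct-5-en-2-one (racemic; SMILES shows the enantiomer carried on) | O=C1C(OC)(OC)[C@H]2C[C@H](O)[C@@H]1C=C2C | intermediate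
8 | (1S,4S,7S)-7-hydroxy-3,3-dimethoxy-5-methylbicyclo[2.2.2]oct-5-en-2-one | O=C1C(OC)(OC)[C@H]2C[C@H](O)[C@@H]1C=C2C | intermediate
9 | (1S,4S,7S)-7-(tert-butyldimethylsilyloxy)-3,3-dimethoxy-5-methylbicyclo[2.2.2]oct-5-en-2-one | O=C1C(OC)(OC)[C@H]2C[C@H](O[Si](C)(C)C(C)(C)C)[C@@H]1C=C2C | intermediate
10 | (1S,4R,7S)-7-(tert-butyldimethylsilyloxy)-5-methylbicyclo[2.2.2]oct-5-en-2-one | O=C1C[C@H]2C[C@H](O[Si](C)(C)C(C)(C)C)[C@@H]1C=C2C | intermediate
11 | propargyl alcohol | C#CCO | starting material
12 | 4-methoxybenzyl propargyl ether | C#CCOCc1ccc(OC)cc1 | intermediate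
13 | (E)-[3-(4-methoxybenzyloxy)prop-1-enyl]zirconocene chloride | Cl[Zr](/C=C/COCc1ccc(OC)cc1)(C1C=CC=C1)C1C=CC=C1 | intermediate (not isolated)
14 | (E)-1-iodo-3-(4-methoxybenzyloxy)prop-1-ene | I/C=C/COCc1ccc(OC)cc1 | intermediate
15 | (E)-3-(4-methoxybenzyloxy)prop-1-enyllithium | [Li]/C=C/COCc1ccc(OC)cc1 | intermediate (not isolated)
16 | 7-(tert-butyldimethylsilyloxy)-2-[(E)-3-(4-methoxybenzyloxy)prop-1-enyl]-5-methylbicyclo[2.2.2]oct-5-en-2-ol, alkenyl group syn to the C5=C6 bridge, hydroxyl syn to the C7–C8 bridge, bridgeheads as in 10 | O[C@@]1(/C=C/COCc3ccc(OC)cc3)C[C@H]2C[C@H](O[Si](C)(C)C(C)(C)C)[C@@H]1C=C2C | intermediate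
17 | potassium alkoxide of 16 | [K+].[O-][C@@]1(/C=C/COCc3ccc(OC)cc3)C[C@H]2C[C@H](O[Si](C)(C)C(C)(C)C)[C@@H]1C=C2C | intermediate (not isolated)
18 | potassium C7 enolate (C7=C8) of the cis-decalin: C1=C2, 3α-OSi(t-Bu)Me2, 5α-H, 9β-CH2O-(4-methoxybenzyl), 10α-CH3 | [K+].[O-]C1=C[C@H](COCc3ccc(OC)cc3)[C@]2(C)C=C[C@@H](O[Si](C)(C)C(C)(C)C)C[C@@H]2C1 | intermediate (not isolated)
19 | C7 trimethylsilyl enol ether (C7=C8) of the cis-decalin: C1=C2, 3α-OSi(t-Bu)Me2, 5α-H, 9β-CH2O-(4-methoxybenzyl), 10α-CH3 | C[Si](C)(C)OC1=C[C@H](COCc3ccc(OC)cc3)[C@]2(C)C=C[C@@H](O[Si](C)(C)C(C)(C)C)C[C@@H]2C1 | intermediate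
20 | Mannich base: C7 ketone with CH2NMe2 on C8 (C8 epimers), other groups as in 19 | O=C1C(CN(C)C)[C@H](COCc3ccc(OC)cc3)[C@]2(C)C=C[C@@H](O[Si](C)(C)C(C)(C)C)C[C@@H]2C1 | intermediate (not isolated)
21 | trimethylammonium iodide of 20 | O=C1C(C[N+](C)(C)C)[C@H](COCc3ccc(OC)cc3)[C@]2(C)C=C[C@@H](O[Si](C)(C)C(C)(C)C)C[C@@H]2C1.[I-] | intermediate (not isolated)
22 | α-methylene ketone: C7 ketone, C8=C17, C1=C2, 3α-OSi(t-Bu)Me2, 5α-H, 9β-CH2O-(4-methoxybenzyl), 10α-CH3 | O=C1C(=C)[C@H](COCc3ccc(OC)cc3)[C@]2(C)C=C[C@@H](O[Si](C)(C)C(C)(C)C)C[C@@H]2C1 | intermediate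
23 | C7 allylic alcohol of 22 (C7 epimers) | OC1C(=C)[C@H](COCc3ccc(OC)cc3)[C@]2(C)C=C[C@@H](O[Si](C)(C)C(C)(C)C)C[C@@H]2C1 | intermediate
24 | C7 methyl carbonate of 23 | COC(=O)OC1C(=C)[C@H](COCc3ccc(OC)cc3)[C@]2(C)C=C[C@@H](O[Si](C)(C)C(C)(C)C)C[C@@H]2C1 | intermediate
25 | cis-octalin: C8 exocyclic methylene, C1=C2, 3α-OSi(t-Bu)Me2, 5α-H, 9β-CH2O-(4-methoxybenzyl), 10α-CH3 | C=C1[C@H](COCc3ccc(OC)cc3)[C@]2(C)C=C[C@@H](O[Si](C)(C)C(C)(C)C)C[C@@H]2CC1 | intermediate
26 | 3α-allylic alcohol of 25 | C=C1[C@H](COCc3ccc(OC)cc3)[C@]2(C)C=C[C@@H](O)C[C@@H]2CC1 | intermediate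
27 | enone: C3 ketone, C1=C2, C8 exocyclic methylene, 5α-H, 9β-CH2O-(4-methoxybenzyl), 10α-CH3 | C=C1[C@H](COCc3ccc(OC)cc3)[C@]2(C)C=CC(=O)C[C@@H]2CC1 | intermediate
28 | prenyl bromide | CC(C)=CCBr | starting material
29 | lithium dienolate of 27 (C3–OLi, C3=C4) | C=C1[C@H](COCc3ccc(OC)cc3)[C@]2(C)C=CC(O[Li])=C[C@@H]2CC1 | intermediate (not isolated)
30 | 4-prenyl enone (C4 epimers) | C=C1[C@H](COCc3ccc(OC)cc3)[C@]2(C)C=CC(=O)C(CC=C(C)C)[C@@H]2CC1 | intermediate
31 | lithium enolate of 30 (C3–OLi, C3=C4) | C=C1[C@H](COCc3ccc(OC)cc3)[C@]2(C)C=CC(O[Li])=C(CC=C(C)C)[C@@H]2CC1 | intermediate (not isolated)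
32 | 4α-methyl-4β-prenyl enone | C=C1[C@H](COCc3ccc(OC)cc3)[C@]2(C)C=CC(=O)[C@](C)(CC=C(C)C)[C@@H]2CC1 | intermediate
33 | saturated C3 ketone: 4α-methyl, 4β-prenyl, 5α-H, C8 exocyclic methylene, 9β-CH2O-(4-methoxybenzyl), 10α-CH3 | C=C1[C@H](COCc3ccc(OC)cc3)[C@]2(C)CCC(=O)[C@](C)(CC=C(C)C)[C@@H]2CC1 | intermediate
34 | 3β-alcohol of 33 | C=C1[C@H](COCc3ccc(OC)cc3)[C@]2(C)CC[C@H](O)[C@](C)(CC=C(C)C)[C@@H]2CC1 | intermediate
35 | 3β-triethylsilyl ether of 34 | C=C1[C@H](COCc3ccc(OC)cc3)[C@]2(C)CC[C@H](O[Si](CC)(CC)CC)[C@](C)(CC=C(C)C)[C@@H]2CC1 | intermediate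
36 | side-chain epoxide: 4β-(3,3-dimethyloxiran-2-yl)methyl (epimers at the oxirane CH) | C=C1[C@H](COCc3ccc(OC)cc3)[C@]2(C)CC[C@H](O[Si](CC)(CC)CC)[C@](C)(CC4OC4(C)C)[C@@H]2CC1 | intermediate
37 | tertiary alcohol: 4β-(3-hydroxy-3-methylbutyl), 3β-OSiEt3, 9β-CH2O-(4-methoxybenzyl) | C=C1[C@H](COCc3ccc(OC)cc3)[C@]2(C)CC[C@H](O[Si](CC)(CC)CC)[C@](C)(CCC(C)(C)O)[C@@H]2CC1 | intermediate
38 | C11 primary alcohol: 9β-CH2OH, 3β-OSiEt3, 4β-(3-hydroxy-3-methylbutyl) | C=C1[C@H](CO)[C@]2(C)CC[C@H](O[Si](CC)(CC)CC)[C@](C)(CCC(C)(C)O)[C@@H]2CC1 | intermediate
39 | C11 iodide: 9β-CH2I, otherwise as 38 | C=C1[C@H](CI)[C@]2(C)CC[C@H](O[Si](CC)(CC)CC)[C@](C)(CCC(C)(C)O)[C@@H]2CC1 | intermediate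
40 | methyl acetoacetate | CC(=O)CC(=O)OC | starting material
41 | malonyl dichloride | O=C(Cl)CC(=O)Cl | starting material
42 | methyl 4-hydroxy-2-methyl-6-oxo-6H-pyran-3-carboxylate | COC(=O)C1=C(C)OC(=O)C=C1O | intermediate
43 | methyl 4-hydroxy-5-iodo-2-methyl-6-oxo-6H-pyran-3-carboxylate | COC(=O)C1=C(C)OC(=O)C(I)=C1O | intermediate
44 | 4-hydroxy-3-iodo-2-methoxy-5-(methoxycarbonyl)-6-methylpyrylium triflate | COC(=O)c1c(C)[o+]c(OC)c(I)c1O.[O-]S(=O)(=O)C(F)(F)F | intermediate (not isolated)
45 | methyl 5-iodo-6-methoxy-2-methyl-4-oxo-4H-pyran-3-carboxylate | COC(=O)C1=C(C)OC(OC)=C(I)C1=O | intermediate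
46 | C11 alkyllithium with lithium tertiary alkoxide, derived from 39 | C=C1[C@H](C[Li])[C@]2(C)CC[C@H](O[Si](CC)(CC)CC)[C@](C)(CCC(C)(C)O[Li])[C@@H]2CC1 | intermediate (not isolated)
47 | C11 alkylzinc chloride with lithium tertiary alkoxide | C=C1[C@H](C[Zn]Cl)[C@]2(C)CC[C@H](O[Si](CC)(CC)CC)[C@](C)(CCC(C)(C)O[Li])[C@@H]2CC1 | intermediate (not isolated)
48 | coupled product: 9β-CH2-[2-methoxy-5-(methoxycarbonyl)-6-methyl-4-oxo-4H-pyran-3-yl], 3β-OSiEt3, 4β-(3-hydroxy-3-methylbutyl) | C=C1[C@H](CC3=C(OC)OC(C)=C(C(=O)OC)C3=O)[C@]2(C)CC[C@H](O[Si](CC)(CC)CC)[C@](C)(CCC(C)(C)O)[C@@H]2CC1 | intermediate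
49 | tertiary formate of 48 (3β-OSiEt3 retained) | C=C1[C@H](CC3=C(OC)OC(C)=C(C(=O)OC)C3=O)[C@]2(C)CC[C@H](O[Si](CC)(CC)CC)[C@](C)(CCC(C)(C)OC=O)[C@@H]2CC1 | intermediate
50 | CNP0292250.1: 3β-hydroxy, 4α-methyl, 4β-(3-formyloxy-3-methylbutyl), 5α-H, C8 exocyclic methylene, 9β-CH2-(methoxypyranone ester), 10α-methyl | C=C1[C@H](CC3=C(OC)OC(C)=C(C(=O)OC)C3=O)[C@]2(C)CC[C@H](O)[C@](C)(CCC(C)(C)OC=O)[C@@H]2CC1 | target

## Step count and risk

Total step count: 31. Longest linear sequence: 26 steps (steps 1–6, 9–25 and 29–31). Side branches: steps 7–8 (alkenyl iodide 14) and steps 26–28 (iodopyranone 45).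

Least certain steps:

**Step 2 (key step).** The transient dienone 5 may be lost by self-dimerisation or by addition of solvent, the vinyl ether 3 may be consumed by acid-catalysed acetal formation with methanol and the acetic acid that is released, and regio- or endo-selectivity may be incomplete with the extra methyl group on the diene. Fallback, from 4 back to 6: 4 is oxidised under the same conditions without a dienophile and the Diels–Alder dimer F1 of 5 is isolated. F1 is then heated with excess 3 in mesitylene (about 200–220 °C, sealed tube). Retro-Diels–Alder cleavage releases 5 in the absence of acid and alcohol, and it is trapped by 3 to give racemic 6.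

**Step 14 (with step 11 before it).** Hydride may be delivered to the exocyclic terminus C17, giving the endocyclic C7=C8 alkene with a C8 methyl group. A palladium hydride may move the new alkene into the ring, or the π-allyl complex may lose a β-hydrogen to a diene. Earlier, the α-methylene ketone 22 may isomerise into conjugation with C9 or dimerise. Fallback, from 20 (isolated after the first operation of step 11) back to 25: 20 is reduced with NaBH4 to amino alcohol F2. F2 is converted with phenyl chlorothionoformate and pyridine into thionocarbonate F3. Barton–McCombie deoxygenation (Bu3SnH, AIBN, toluene, 80 °C) gives amine F4. Oxidation with mCPBA at −78 °C gives N-oxide F5, and warming causes Cope elimination (the only β-hydrogen is on C8) to the exocyclic alkene 25.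

**Step 18.** Enolisation of the hindered tertiary α'-carbon may be slow, and facial selectivity may be poor or opposite to that expected, because the α face carries the syn-axial C20. Methylation syn to C6 would give the C4 epimer. Fallback, from 27 back to 32: the order of the alkylations is reversed. 27 is methylated first (LiN(i-Pr)2, MeI) to 4-methyl enone F6, and the enolate of F6 is then alkylated with 28. If the second electrophile enters syn to C6, this order places the prenyl group β and C18 α, as in 32.

**Step 29.** Transmetalation and reductive elimination may be slow at the pyranone carbon, which is flanked by the methoxy and carbonyl groups, with a β-branched alkylzinc. The organometallic may be protonated or undergo Wurtz-type coupling during the exchange, and the lithium alkoxide may interfere. Fallback, from 38 back to 48: 38 is oxidised with Dess–Martin periodinane to aldehyde F7. F7 is condensed with hydroxypyranone 42 in the presence of Hantzsch ester and catalytic L-proline (Knoevenagel condensation and in-situ conjugate reduction, reductive alkylation at the pyranone C3) to give the 4-hydroxy-2-pyranone F8. F8 is O-methylated with MeOTf and then aqueous NaHCO3, as in step 28, to give 48. In this fallback, the aldehyde must be handled cold and briefly to limit epimerisation at C9.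

## Further compounds

F1 | step 2 | Diels–Alder dimer of 5: 3,3,10,10-tetramethoxy-7,11-dimethyltricyclo[6.2.2.0(2,7)]dodeca-5,11-diene-4,9-dione, endo (racemic) | COC1(OC)C(=O)C=C[C@@]2(C)[C@@H]1[C@@H]1C(OC)(OC)C(=O)[C@H]2C=C1C
F2 | step 14 | amino alcohol: C7–OH, C8–CH2NMe2 (epimers at C7 and C8), other groups as in 20 | OC1C(CN(C)C)[C@H](COCc3ccc(OC)cc3)[C@]2(C)C=C[C@@H](O[Si](C)(C)C(C)(C)C)C[C@@H]2C1
F3 | step 14 | C7 O-phenyl thionocarbonate of F2 | S=C(Oc3ccccc3)OC1C(CN(C)C)[C@H](COCc4ccc(OC)cc4)[C@]2(C)C=C[C@@H](O[Si](C)(C)C(C)(C)C)C[C@@H]2C1
F4 | step 14 | C7-deoxygenated amine: C8–CH2NMe2, C7 = CH2 | CN(C)CC1[C@H](COCc3ccc(OC)cc3)[C@]2(C)C=C[C@@H](O[Si](C)(C)C(C)(C)C)C[C@@H]2CC1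
F5 | step 14 | N-oxide of F4 | C[N+](C)([O-])CC1[C@H](COCc3ccc(OC)cc3)[C@]2(C)C=C[C@@H](O[Si](C)(C)C(C)(C)C)C[C@@H]2CC1
F6 | step 18 | 4-methyl enone (C4 epimers), otherwise as 27 | C=C1[C@H](COCc3ccc(OC)cc3)[C@]2(C)C=CC(=O)C(C)[C@@H]2CC1
F7 | step 29 | C11 aldehyde: 9β-CHO, 3β-OSiEt3, 4β-(3-hydroxy-3-methylbutyl) | C=C1[C@H](C=O)[C@]2(C)CC[C@H](O[Si](CC)(CC)CC)[C@](C)(CCC(C)(C)O)[C@@H]2CC1
F8 | step 29 | 9β-CH2-[4-hydroxy-5-(methoxycarbonyl)-6-methyl-2-oxo-2H-pyran-3-yl] compound, otherwise as 48 | C=C1[C@H](CC3=C(O)C(C(=O)OC)=C(C)OC3=O)[C@]2(C)CC[C@H](O[Si](CC)(CC)CC)[C@](C)(CCC(C)(C)O)[C@@H]2CC1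
A1 | alternative 1 | cis-decalin with C8 ketone, C9 exocyclic methylene, C1=C2, 3-silyloxy and quaternary C4 | O=C1CC[C@H]2[C@@](C)(CCC(C)(C)O[Si](CC)(CC)CC)[C@@H](O[Si](C)(C)C(C)(C)C)C=C[C@@]2(C)C1=C
A2 | alternative 1 | Heck substrate: ring-A cyclohexene (C1=C10) with a 4-iodo-3-oxopent-4-enyl chain on C5 | C=C(I)C(=O)CC[C@H]1[C@@](C)(CCC(C)(C)O[Si](CC)(CC)CC)[C@@H](O[Si](C)(C)C(C)(C)C)CC=C1C
A3 | alternative 2 | cis-decalin C8 enol triflate with C3 methyl enol ether and 9-benzyloxymethyl group | O=S(=O)(OC1=CC[C@H]2C(CCC(C)(C)O[Si](CC)(CC)CC)=C(OC)CC[C@@]2(C)[C@H]1COCc1ccccc1)C(F)(F)F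
A4 | alternative 2 | 2-vinylbicyclo[2.2.2]oct-5-en-2-ol with bridgehead methoxy and methyl groups (vinyl syn to the alkene bridge) | C=C[C@@]1(O)[C@H](COCc2ccccc2)[C@]2(C)CC[C@@]1(OC)C(CCC(C)(C)O[Si](CC)(CC)CC)=C2
A5 | alternative 3 | cis-fused octalin methyl ester (C6=C7, ester on C9) | C1C=C[C@H]2[C@H](CCC(C)(C)O[Si](CC)(CC)CC)[C@@H](O[Si](C)(C)C(C)(C)C)CC[C@@]2(C)[C@H]1C(=O)OC
A6 | alternative 3 | (2Z,8Z)-trienoate: methyl 3-methyldeca-2,8,10-trienoate with 6-silyloxy and 7-(3-silyloxy-3-methylbutyl) groups | COC(=O)/C=C(C)\CC[C@H](O[Si](C)(C)C(C)(C)C)[C@@H](CCC(C)(C)O[Si](CC)(CC)CC)/C=C\C=C
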